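Ring A is disconnected across four bonds (C8–C8a, C7–C8, C5–C6, C4a–C5). This traces the flavone to a kojic-acid-derived 4-pyranone that already carries ring B and the 3-methoxy group, and to a siloxyalkyne holding the whole hydrated prenyl chain. The key step exploits the row C5–OH, C6–alkyl, C7–O, C8–H that ring A carries on the C4a–C8a bond of ring C: a light-triggered Wolff rearrangement and ynol ether benzannulation should install this pattern in one operation. Its precursor is a 6-aryl-5-methoxy-4-pyranone with a diazoacetyl group at C2, whose C2=C3 bond serves as the ene unit. One global desilylation then gives the target.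

Key step: step 9

Remark: the target has no stereocentre. The 4'-oxygen is carried as a TBS ether (boronic acid 4 is taken to be a catalogue compound) so that a single fluoride treatment removes all three silyl groups at the end. Bond labels use flavone numbering.

Step 1
Reactants: 1 kojic acid [5-hydroxy-2-(hydroxymethyl)-4H-pyran-4-one]
Product: 2 2-bromo-3-hydroxy-6-(hydroxymethyl)-4H-pyran-4-one
Conditions: NBS (1.05 equiv), MeCN, 0 °C to rt
Reagents that add atoms: N-bromosuccinimide, O=C1CCC(=O)N1Br
Why: Electrophilic bromination of the enolic hydroxypyranone should occur at C6 of kojic acid, the position ortho to the free OH at which kojic acid also reacts in Mannich and hydroxymethylation reactions.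

Step 2
Reactants: 2 2-bromo-3-hydroxy-6-(hydroxymethyl)-4H-pyran-4-one
Product: 3 2-bromo-6-(hydroxymethyl)-3-methoxy-4H-pyran-4-one
Conditions: MeI, K2CO3, DMF, rt
Reagents that add atoms: iodomethane, CI
Why: Williamson O-alkylation, in which carbonate deprotonates only the acidic enolic OH, so the primary alcohol should stay free.

Step 3
Reactants: 3 2-bromo-6-(hydroxymethyl)-3-methoxy-4H-pyran-4-one; 4 [4-(tert-butyldimethylsilyloxy)phenyl]boronic acid
Product: 5 2-[4-(tert-butyldimethylsilyloxy)phenyl]-6-(hydroxymethyl)-3-methoxy-4H-pyran-4-one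
Conditions: Pd(dppf)Cl2 (5 mol %), K3PO4, degassed 1,4-dioxane/H2O, 70 °C
Reagents that add atoms: none
Why: Suzuki–Miyaura coupling, in which the C–Br bond at the β-position of the pyranone enone should add readily to zerovalent palladium, while phosphate base at moderate temperature is expected to spare the aryl silyl ether and the free alcohol.

Step 4
Reactants: 5 2-[4-(tert-butyldimethylsilyloxy)phenyl]-6-(hydroxymethyl)-3-methoxy-4H-pyran-4-one
Product: 7 6-[4-(tert-butyldimethylsilyloxy)phenyl]-5-methoxy-4-oxo-4H-pyran-2-carboxylic acid, via pyranone-2-carbaldehyde 6 (not isolated)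
Conditions: TEMPO (cat.), NaOCl (cat.), NaClO2, MeCN/phosphate buffer (pH 6.7), 35 °C
Reagents that add atoms: sodium chlorite, [Na+].[O-]Cl=O
Why: TEMPO-catalysed oxidation with chlorite as terminal oxidant (Zhao variant of the Anelli oxidation, with a Pinnick-type aldehyde stage) works near neutral pH with only catalytic hypochlorite, so the electron-rich aryl ring and the silyl ether should survive.

Step 5
Reactants: 7 6-[4-(tert-butyldimethylsilyloxy)phenyl]-5-methoxy-4-oxo-4H-pyran-2-carboxylic acid
Product: 9 1-{6-[4-(tert-butyldimethylsilyloxy)phenyl]-5-methoxy-4-oxo-4H-pyran-2-yl}-2-diazoethan-1-one, via acid chloride 8 (not isolated)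
Conditions: (COCl)2 (1.2 equiv), cat. DMF, CH2Cl2, 0 °C to rt, evaporate; then CH2N2 (3 equiv), Et2O, 0 °C
Reagents that add atoms: diazomethane, C=[N+]=[N-]; oxalyl chloride, O=C(Cl)C(=O)Cl (chlorine of 8 only)
Why: Acylation of diazomethane as in the first stage of the Arndt–Eistert sequence, where excess diazomethane removes HCl as chloromethane and so keeps the diazo ketone from becoming a chloromethyl ketone.

Step 6
Reactants: 10 methyl pent-4-ynoate
Product: 12 2-methylhex-5-yn-2-ol, via hex-5-yn-2-one 11 (not isolated)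
Conditions: MeMgBr (3.3 equiv), THF, 0 °C to rt; aq NH4Cl
Reagents that add atoms: methylmagnesium bromide, C[Mg]Br
Why: Double Grignard addition to the ester through the methyl ketone gives the tertiary alcohol, with one further equivalent of MeMgBr consumed by the acidic alkyne C–H, which is restored on quench.

Step 7
Reactants: 12 2-methylhex-5-yn-2-ol
Product: 13 triethyl[(2-methylhex-5-yn-2-yl)oxy]silane
Conditions: TESOTf, 2,6-lutidine, CH2Cl2, −78 to 0 °C
Reagents that add atoms: triethylsilyl triflate, CC[Si](CC)(CC)OS(=O)(=O)C(F)(F)F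
Why: Silylation of a hindered tertiary alcohol with a silyl triflate and 2,6-lutidine is reliable, and the TES ether masks the OH against the organolithium reagents and the ketene of later steps.

Step 8
Reactants: 13 triethyl[(2-methylhex-5-yn-2-yl)oxy]silane
Product: 16 triisopropyl{[5-methyl-5-(triethylsilyloxy)hex-1-yn-1-yl]oxy}silane, via lithium acetylide 14 (not isolated), via lithium ynolate 15 (not isolated)
Conditions: n-BuLi, THF, −78 °C; t-BuOOLi (from t-BuOOH and LiN(SiMe3)2), −78 to 0 °C; TIPSOTf, −78 to 0 °C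
Reagents that add atoms: tert-butyl hydroperoxide, CC(C)(C)OO; triisopropylsilyl triflate, CC(C)[Si](OS(=O)(=O)C(F)(F)F)(C(C)C)C(C)C; n-butyllithium, [Li]CCCC (lithium of 14 and 15 only)
Why: Julia-type oxidation of a lithium acetylide by lithium tert-butyl peroxide gives the lithium ynolate, which the bulky TIPS triflate should silylate on oxygen and not on carbon.

Step 9
Reactants: 9 1-{6-[4-(tert-butyldimethylsilyloxy)phenyl]-5-methoxy-4-oxo-4H-pyran-2-yl}-2-diazoethan-1-one; 16 triisopropyl{[5-methyl-5-(triethylsilyloxy)hex-1-yn-1-yl]oxy}silane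
Product: 21 2-[4-(tert-butyldimethylsilyloxy)phenyl]-5-hydroxy-3-methoxy-6-[3-methyl-3-(triethylsilyloxy)butyl]-7-(triisopropylsilyloxy)-4H-chromen-4-one, via pyranonylketene 17 (not isolated), via cyclobutenone 18 (not isolated), via dienylketene 19 (not isolated), via cyclohexadienone 20 (not isolated)
Conditions: 16 (1.5 equiv), hν (blue LED, 440–450 nm), degassed ClCH2CH2Cl, rt; then 80 °C
Reagents that add atoms: none
Why: Excitation of the diazo n→π* band expels N2 and triggers Wolff rearrangement (pyranone C2 migrates, making C8–C8a) to ketene 17; the nucleophilic, alkyl-bearing carbon of ynol ether 16 then attacks the ketene carbonyl carbon, so the stepwise [2+2] gives cyclobutenone 18 with C5–C6 and C7–C8 formed and the chain placed between the two oxygens. Reversible 4π electrocyclic opening gives dienylketene 19, and thermal disrotatory 6π electrocyclisation of the ketene carbon onto pyranone C3 forms C4a–C5 and closes ring A as dienone 20, which tautomerises to the hydrogen-bonded 5-phenol 21. The closest known reaction is the Danheiser benzannulation in its diazo ketone variant with siloxyalkynes, applied here to a diazo ketone whose ene unit is the pyranone C2=C3 bond. No stereocentre remains, since those at C4 of 18 and C4a of 20 are transient and racemic. Regiochemistry rests on the polarity of the ynol ether and on C3–H being the only carbon terminus open to the 6π closure; selective excitation rests on blue light reaching the diazo chromophore but not the aryl pyranone, which should suppress pyranone photoisomerisation.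

Step 10
Reactants: 21 2-[4-(tert-butyldimethylsilyloxy)phenyl]-5-hydroxy-3-methoxy-6-[3-methyl-3-(triethylsilyloxy)butyl]-7-(triisopropylsilyloxy)-4H-chromen-4-one
Product: 22 topazolin hydrate [5,7-dihydroxy-6-(3-hydroxy-3-methylbutyl)-2-(4-hydroxyphenyl)-3-methoxy-4H-chromen-4-one]
Conditions: TBAF (4 equiv), THF, 0 °C to rt; then AcOH
Reagents that add atoms: none
Why: Fluoride-mediated desilylation should cleave both aryl silyl ethers and the tertiary TES ether in one operation without acid, which avoids cyclisation of the tertiary alcohol onto the 5- or 7-OH.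

Compound list
1 | kojic acid, 5-hydroxy-2-(hydroxymethyl)-4H-pyran-4-one | O=c1cc(CO)occ1O | starting material
2 | 2-bromo-3-hydroxy-6-(hydroxymethyl)-4H-pyran-4-one | O=c1cc(CO)oc(Br)c1O | intermediate
3 | 2-bromo-6-(hydroxymethyl)-3-methoxy-4H-pyran-4-one | COc1c(Br)oc(CO)cc1=O | intermediate
4 | [4-(tert-butyldimethylsilyloxy)phenyl]boronic acid | CC(C)(C)[Si](C)(C)Oc1ccc(B(O)O)cc1 | starting material
5 | 2-[4-(tert-butyldimethylsilyloxy)phenyl]-6-(hydroxymethyl)-3-methoxy-4H-pyran-4-one | COc1c(-c2ccc(O[Si](C)(C)C(C)(C)C)cc2)oc(CO)cc1=O | intermediate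
6 | 6-[4-(tert-butyldimethylsilyloxy)phenyl]-5-methoxy-4-oxo-4H-pyran-2-carbaldehyde (not isolated) | COc1c(-c2ccc(O[Si](C)(C)C(C)(C)C)cc2)oc(C=O)cc1=O | intermediate
7 | 6-[4-(tert-butyldimethylsilyloxy)phenyl]-5-methoxy-4-oxo-4H-pyran-2-carboxylic acid | COc1c(-c2ccc(O[Si](C)(C)C(C)(C)C)cc2)oc(C(=O)O)cc1=O | intermediate
8 | 6-[4-(tert-butyldimethylsilyloxy)phenyl]-5-methoxy-4-oxo-4H-pyran-2-carbonyl chloride (not isolated) | COc1c(-c2ccc(O[Si](C)(C)C(C)(C)C)cc2)oc(C(=O)Cl)cc1=O | intermediate
9 | 1-{6-[4-(tert-butyldimethylsilyloxy)phenyl]-5-methoxy-4-oxo-4H-pyran-2-yl}-2-diazoethan-1-one | COc1c(-c2ccc(O[Si](C)(C)C(C)(C)C)cc2)oc(C(=O)C=[N+]=[N-])cc1=O | intermediate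
10 | methyl pent-4-ynoate | COC(=O)CCC#C | starting material
11 | hex-5-yn-2-one (not isolated) | CC(=O)CCC#C | intermediate
12 | 2-methylhex-5-yn-2-ol | CC(C)(O)CCC#C | intermediate
13 | triethyl[(2-methylhex-5-yn-2-yl)oxy]silane | C#CCCC(C)(C)O[Si](CC)(CC)CC | intermediate
14 | [5-methyl-5-(triethylsilyloxy)hex-1-yn-1-yl]lithium (not isolated) | [Li]C#CCCC(C)(C)O[Si](CC)(CC)CC | intermediate
15 | lithium 5-methyl-5-(triethylsilyloxy)hex-1-yn-1-olate (not isolated) | [Li+].[O-]C#CCCC(C)(C)O[Si](CC)(CC)CC | intermediate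
16 | triisopropyl{[5-methyl-5-(triethylsilyloxy)hex-1-yn-1-yl]oxy}silane | CC(C)[Si](OC#CCCC(C)(C)O[Si](CC)(CC)CC)(C(C)C)C(C)C | intermediate
17 | 2-{6-[4-(tert-butyldimethylsilyloxy)phenyl]-5-methoxy-4-oxo-4H-pyran-2-yl}ethen-1-one (not isolated) | COc1c(-c2ccc(O[Si](C)(C)C(C)(C)C)cc2)oc(C=C=O)cc1=O | intermediate
18 | 4-{6-[4-(tert-butyldimethylsilyloxy)phenyl]-5-methoxy-4-oxo-4H-pyran-2-yl}-2-[3-methyl-3-(triethylsilyloxy)butyl]-3-(triisopropylsilyloxy)cyclobut-2-en-1-one, racemic at C4 (not isolated) | O=C1C(CCC(C)(C)O[Si](CC)(CC)CC)=C(O[Si](C(C)C)(C(C)C)C(C)C)C1c1cc(=O)c(OC)c(-c2ccc(O[Si](C)(C)C(C)(C)C)cc2)o1 | intermediate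
19 | (3E)-4-{6-[4-(tert-butyldimethylsilyloxy)phenyl]-5-methoxy-4-oxo-4H-pyran-2-yl}-2-[3-methyl-3-(triethylsilyloxy)butyl]-3-(triisopropylsilyloxy)buta-1,3-dien-1-one (not isolated) | O=C=C(CCC(C)(C)O[Si](CC)(CC)CC)/C(O[Si](C(C)C)(C(C)C)C(C)C)=C\c1cc(=O)c(OC)c(-c2ccc(O[Si](C)(C)C(C)(C)C)cc2)o1 | intermediate
20 | 2-[4-(tert-butyldimethylsilyloxy)phenyl]-3-methoxy-6-[3-methyl-3-(triethylsilyloxy)butyl]-7-(triisopropylsilyloxy)-4H-chromene-4,5(4aH)-dione, racemic at C4a (not isolated) | O=C1C(CCC(C)(C)O[Si](CC)(CC)CC)=C(O[Si](C(C)C)(C(C)C)C(C)C)C=C2OC(-c3ccc(O[Si](C)(C)C(C)(C)C)cc3)=C(OC)C(=O)C12 | intermediate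
21 | 2-[4-(tert-butyldimethylsilyloxy)phenyl]-5-hydroxy-3-methoxy-6-[3-methyl-3-(triethylsilyloxy)butyl]-7-(triisopropylsilyloxy)-4H-chromen-4-one | COc1c(-c2ccc(O[Si](C)(C)C(C)(C)C)cc2)oc2cc(O[Si](C(C)C)(C(C)C)C(C)C)c(CCC(C)(C)O[Si](CC)(CC)CC)c(O)c2c1=O | intermediate
22 | topazolin hydrate, 5,7-dihydroxy-6-(3-hydroxy-3-methylbutyl)-2-(4-hydroxyphenyl)-3-methoxy-4H-chromen-4-one | COc1c(-c2ccc(O)cc2)oc2cc(O)c(CCC(C)(C)O)c(O)c2c1=O | target

Total step count: 10. Longest linear sequence: 7 steps (steps 1–5, 9 and 10, from kojic acid 1 to 22); the alkyne branch (steps 6–8) is 3 steps.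

Steps most likely to fail

Step 9. Several things may go wrong. Light may also be absorbed by the aryl pyranone, leading to photoisomerisation of the 4-pyranone or hydrogen abstraction from the neighbouring methoxy group. The excited diazo ketone may follow carbene pathways instead of rearranging, the ketene may dimerise, or the cyclobutenone may not open and close cleanly. The fallback is a light-free entry to the same ketene; it sets out from 9 and comes back to the route at cyclobutenone 18. Diazo ketone 9 would be homologated in the dark by an Arndt–Eistert reaction (PhCO2Ag cat., Et3N, THF/H2O) to 2-{6-[4-(tert-butyldimethylsilyloxy)phenyl]-5-methoxy-4-oxo-4H-pyran-2-yl}acetic acid F1. This would be converted with (COCl)2 and cat. DMF at 0 °C into 2-{6-[4-(tert-butyldimethylsilyloxy)phenyl]-5-methoxy-4-oxo-4H-pyran-2-yl}acetyl chloride F2. Slow addition of Et3N to F2 and 16 in toluene at rt should then generate ketene 17 by dehydrochlorination and capture it as 18, and heating at 80–110 °C should complete the cascade to 21.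

Step 5. The chlorinating agent may attack the pyranone carbonyl (chloropyrylium formation), residual HCl may turn the diazo ketone into a chloromethyl ketone, or diazomethane may add as a dipole across the electron-poor C2=C3 bond. The fallback replaces acylation of diazomethane by diazo transfer; it sets out from 7 and comes back at 9. Acid 7 would be coupled (MeNHOMe·HCl, EDC·HCl, i-Pr2NEt, CH2Cl2) to 6-[4-(tert-butyldimethylsilyloxy)phenyl]-N,5-dimethoxy-N-methyl-4-oxo-4H-pyran-2-carboxamide F3. MeMgBr in THF at −78 °C should give 2-acetyl-6-[4-(tert-butyldimethylsilyloxy)phenyl]-5-methoxy-4H-pyran-4-one F4. A detrifluoroacetylative diazo transfer would follow: LiN(SiMe3)2 and CF3CO2CH2CF3 at −78 °C to give 1-{6-[4-(tert-butyldimethylsilyloxy)phenyl]-5-methoxy-4-oxo-4H-pyran-2-yl}-4,4,4-trifluorobutane-1,3-dione F5, not isolated, then MsN3, Et3N and H2O in MeCN at rt to return 9.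

Step 8. Oxygen transfer to the acetylide may be incomplete, the ynolate may be silylated on carbon to give a silylketene, or the ynol silyl ether may hydrolyse during isolation. The fallback is a Kowalski ester-to-ynolate sequence; it sets out from 13 and comes back at ynolate 15. Oxidative cleavage of the terminal alkyne of 13 (RuCl3 cat., NaIO4, NaHCO3, MeCN/EtOAc/H2O) should give 4-methyl-4-(triethylsilyloxy)pentanoic acid F6, and TMSCHN2 in MeOH/toluene its ester, methyl 4-methyl-4-(triethylsilyloxy)pentanoate F7. Addition of LiCHBr2 (from CH2Br2 and lithium 2,2,6,6-tetramethylpiperidide, THF, −78 °C) should give 1,1-dibromo-5-methyl-5-(triethylsilyloxy)hexan-2-one F8, not isolated. Its enolate (LiN(SiMe3)2) would be treated with n-BuLi and warmed to rt, rearranging to 15, which TIPSOTf converts to 16 as in the route.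

Further compounds
F1 | step 9 | 2-{6-[4-(tert-butyldimethylsilyloxy)phenyl]-5-methoxy-4-oxo-4H-pyran-2-yl}acetic acid | COc1c(-c2ccc(O[Si](C)(C)C(C)(C)C)cc2)oc(CC(=O)O)cc1=O
F2 | step 9 | 2-{6-[4-(tert-butyldimethylsilyloxy)phenyl]-5-methoxy-4-oxo-4H-pyran-2-yl}acetyl chloride | COc1c(-c2ccc(O[Si](C)(C)C(C)(C)C)cc2)oc(CC(=O)Cl)cc1=O
F3 | step 5 | 6-[4-(tert-butyldimethylsilyloxy)phenyl]-N,5-dimethoxy-N-methyl-4-oxo-4H-pyran-2-carboxamide | COc1c(-c2ccc(O[Si](C)(C)C(C)(C)C)cc2)oc(C(=O)N(C)OC)cc1=O
F4 | step 5 | 2-acetyl-6-[4-(tert-butyldimethylsilyloxy)phenyl]-5-methoxy-4H-pyran-4-one | COc1c(-c2ccc(O[Si](C)(C)C(C)(C)C)cc2)oc(C(C)=O)cc1=O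
F5 | step 5 | 1-{6-[4-(tert-butyldimethylsilyloxy)phenyl]-5-methoxy-4-oxo-4H-pyran-2-yl}-4,4,4-trifluorobutane-1,3-dione | COc1c(-c2ccc(O[Si](C)(C)C(C)(C)C)cc2)oc(C(=O)CC(=O)C(F)(F)F)cc1=O
F6 | step 8 | 4-methyl-4-(triethylsilyloxy)pentanoic acid | CC[Si](CC)(CC)OC(C)(C)CCC(=O)O
F7 | step 8 | methyl 4-methyl-4-(triethylsilyloxy)pentanoate | COC(=O)CCC(C)(C)O[Si](CC)(CC)CC
F8 | step 8 | 1,1-dibromo-5-methyl-5-(triethylsilyloxy)hexan-2-one | BrC(Br)C(=O)CCC(C)(C)O[Si](CC)(CC)CC
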